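**Retrosynthetic overview**

1. Ring C last: the 11,14-hydroquinone comes from its quinone (Na2S2O4), the 13-isopropyl group from radical alkylation of that quinone, and the C14 oxygen from Teuber oxidation of an 11-phenol. Ring B is closed before that by Friedel–Crafts acylation (C7–C8).
2. Ring A and the δ-lactone are formed together in one radical cascade (C2–C3, then C4–C5) from an acyclic iodide whose C10 carries the aryl ring, a CH2CH2I arm (C1–C2), a methacrylate ester on O–C20 and a tert-butyl enoate (C5=C6–C7).
3. Enabling feature: the C19(=O)–O–C20 lactone bridge between C4 and C10 (ring A plus lactone = 3-oxabicyclo[3.3.1]nonan-2-one). It lets C3=C4(CH3)–C19 be carried as the methacrylate of the C20 hydroxymethyl group, so the tether fixes C4 and a C2 radical can stitch ring A.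
4. C10 is set by enantioselective desymmetrisation of a 2-aryl-2-(2-silyloxyethyl)propane-1,3-diol, built from 2-bromo-6-methoxyphenol, diethyl malonate and a bromoethyl silyl ether.
5. Order of ring formation: ring C (bought), ring A and the lactone ring together (key step), ring B, then oxidation-state and substituent adjustment of ring C.

Key step: step 10

Remark: atom labels C1–C20 are those of the abietane skeleton of the target.
Assumption: the dinuclear zinc catalyst from (S,S)-ProPhenol acylates the pro-S hydroxymethyl group of 7; if the sense proves opposite, the (R,R)-ligand is used.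

**Route**

Step 1
Reactants: 1 2-bromo-6-methoxyphenol
Product: 2 1-bromo-2-isopropoxy-3-methoxybenzene
Conditions: 2-bromopropane, K2CO3, DMF, 60 °C
Reagents that add atoms: 2-bromopropane, CC(C)Br
Why: Williamson ether synthesis of the phenoxide with a secondary bromide; the isopropyl ether is chosen because it survives base, hydride, radicals and trifluoroacetic acid yet is cleaved by BCl3 without touching the methyl ether.

Step 2
Reactants: 2 1-bromo-2-isopropoxy-3-methoxybenzene; 3 diethyl malonate
Product: 4 diethyl 2-(2-isopropoxy-3-methoxyphenyl)malonate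
Conditions: Pd(dba)2 (2 mol%), P(t-Bu)3 (4 mol%), K3PO4, toluene, 70 °C
Reagents that add atoms: none
Why: Palladium-catalysed α-arylation of a malonate with an aryl bromide, for which a bulky electron-rich trialkylphosphine tolerates ortho-alkoxy groups; the more acidic aryl malonate stays as its enolate and is not arylated twice.

Step 3
Reactants: 4 diethyl 2-(2-isopropoxy-3-methoxyphenyl)malonate; 5 (2-bromoethoxy)(tert-butyl)dimethylsilane
Product: 6 diethyl 2-[2-(tert-butyldimethylsilyloxy)ethyl]-2-(2-isopropoxy-3-methoxyphenyl)malonate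
Conditions: Cs2CO3, NaI (cat.), DMF, 60 °C
Reagents that add atoms: none
Why: SN2 alkylation of the stabilised malonate anion by a primary bromide (iodide-catalysed), which installs the future C1–C2 unit and makes C10 a quaternary, still prochiral carbon.

Step 4
Reactants: 6 diethyl 2-[2-(tert-butyldimethylsilyloxy)ethyl]-2-(2-isopropoxy-3-methoxyphenyl)malonate
Product: 7 2-[2-(tert-butyldimethylsilyloxy)ethyl]-2-(2-isopropoxy-3-methoxyphenyl)propane-1,3-diol
Conditions: LiAlH4, THF, 0 °C to rt; aqueous work-up
Reagents that add atoms: none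
Why: Hydride reduction of both esters of a 2,2-disubstituted malonate to the 1,3-diol; silyl and aryl ethers are inert to LiAlH4 at this temperature.

Step 5
Reactants: 7 2-[2-(tert-butyldimethylsilyloxy)ethyl]-2-(2-isopropoxy-3-methoxyphenyl)propane-1,3-diol; 8 vinyl methacrylate
Product: 9 (S)-2-[2-(tert-butyldimethylsilyloxy)ethyl]-3-hydroxy-2-(2-isopropoxy-3-methoxyphenyl)propyl methacrylate
Conditions: 8 (5 equiv), Et2Zn (10 mol%), (S,S)-ProPhenol ligand (5 mol%), BHT (trace), toluene, −20 °C
Reagents that add atoms: none
Why: Catalytic enantioselective desymmetrisation of a 2-aryl-2-alkylpropane-1,3-diol by acyl transfer from a vinyl ester at a chiral dinuclear zinc alkoxide, which sets C10 by differentiating the enantiotopic hydroxymethyl groups and at the same time places the C3=C4(CH3)–C19 unit on the future C20 oxygen; the conjugated ester resists the 1,3-acyl migration that would racemise the product.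

Step 6
Reactants: 9 (S)-2-[2-(tert-butyldimethylsilyloxy)ethyl]-3-hydroxy-2-(2-isopropoxy-3-methoxyphenyl)propyl methacrylate
Product: 10 (R)-4-(tert-butyldimethylsilyloxy)-2-formyl-2-(2-isopropoxy-3-methoxyphenyl)butyl methacrylate
Conditions: Dess–Martin periodinane, CH2Cl2, 0 °C to rt
Reagents that add atoms: none
Why: Dess–Martin oxidation of the neopentyl primary alcohol under near-neutral conditions gives an aldehyde without α-hydrogen, after which C10 can no longer be scrambled by acyl migration or enolisation.

Step 7
Reactants: 10 (R)-4-(tert-butyldimethylsilyloxy)-2-formyl-2-(2-isopropoxy-3-methoxyphenyl)butyl methacrylate; 11 tert-butyl (triphenylphosphoranylidene)acetate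
Product: 12 tert-butyl (R,E)-6-(tert-butyldimethylsilyloxy)-4-(2-isopropoxy-3-methoxyphenyl)-4-[(methacryloyloxy)methyl]hex-2-enoate
Conditions: toluene, BHT (trace), 90 °C
Reagents that add atoms: none
Why: Wittig olefination with a stabilised ylide, which reacts with the hindered aldehyde on heating, is E-selective and does not add to the methacrylate.

Step 8
Reactants: 12 tert-butyl (R,E)-6-(tert-butyldimethylsilyloxy)-4-(2-isopropoxy-3-methoxyphenyl)-4-[(methacryloyloxy)methyl]hex-2-enoate
Product: 13 tert-butyl (R,E)-6-hydroxy-4-(2-isopropoxy-3-methoxyphenyl)-4-[(methacryloyloxy)methyl]hex-2-enoate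
Conditions: HF·pyridine, THF, 0 °C to rt
Reagents that add atoms: none
Why: Fluoride cleavage of the primary silyl ether under mildly acidic conditions, chosen over basic fluoride so that the freed C2 oxygen cannot add to the enoate at C5 (5-exo oxa-Michael addition).

Step 9
Reactants: 13 tert-butyl (R,E)-6-hydroxy-4-(2-isopropoxy-3-methoxyphenyl)-4-[(methacryloyloxy)methyl]hex-2-enoate
Product: 14 tert-butyl (R,E)-6-iodo-4-(2-isopropoxy-3-methoxyphenyl)-4-[(methacryloyloxy)methyl]hex-2-enoate
Conditions: I2, PPh3, imidazole, CH2Cl2, 0 °C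
Reagents that add atoms: iodine, [I][I]
Why: Appel reaction, in which iodide displaces the alkoxyphosphonium group at the unhindered primary carbon C2 to give the radical precursor.

Step 10
Reactants: 14 tert-butyl (R,E)-6-iodo-4-(2-isopropoxy-3-methoxyphenyl)-4-[(methacryloyloxy)methyl]hex-2-enoate
Product: 15 tert-butyl 2-[(1S,5R,9R)-5-(2-isopropoxy-3-methoxyphenyl)-1-methyl-2-oxo-3-oxabicyclo[3.3.1]nonan-9-yl]acetate
Conditions: (Me3Si)3SiH (1.3 equiv), AIBN (0.2 equiv), PhH (5 mM), 80 °C, syringe-pump addition over 8 h
Reagents that add atoms: none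
Why: The silyl radical abstracts iodine from 14 to give the primary C2 radical, which adds to the unsubstituted CH2 terminus (C3) of the tethered methacrylate in an 8-endo-trig closure (Giese-type addition) to give a tertiary α-ester radical at C4 inside a transient eight-membered lactone; this radical closes onto C5, the β-carbon of the tert-butyl enoate, in a transannular step that is 6-exo-trig for ring A and 6-exo-trig for the δ-lactone, and the resulting C6 α-ester radical takes hydrogen from the silane to carry the chain. The closest known reaction types are 8-endo radical cyclisations that give eight-membered lactones at low hydride-donor concentration and radical macrocyclisation/transannular cyclisation cascades. C4 is set by the tether: once C19–O–C20 and C1–C2–C3 both link C4 to C10, closure onto C5 can only give the bicyclo[3.3.1] lactone with C19 and C20 cis, which puts the C4 methyl group trans to them. C5 is set in a chair-like 6-exo transition state for ring A in which the exocyclic acceptor carbon C6 lies equatorial on the forming carbocycle and over the flat ester bridge, where it meets one syn-axial hydrogen (on C20) instead of two (on C1 and C3), which should give H-5 trans to C20. The step needs chemoselective radical generation (secured by the iodide, which silyl radicals abstract faster than they add to acrylates), regioselective first addition (every other ring closure open to the C2 radical, onto C5, C6 or the arene, is 4-exo or 5-endo) and regioselective second addition at C5 (secured by conjugation of C5=C6 with the ester, which places the new radical at C6). High dilution and slow silane addition should keep premature reduction of the C2 radical slower than the 8-endo step.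

Step 11
Reactants: 15 tert-butyl 2-[(1S,5R,9R)-5-(2-isopropoxy-3-methoxyphenyl)-1-methyl-2-oxo-3-oxabicyclo[3.3.1]nonan-9-yl]acetate
Product: 18 (4S,5R,10R)-11-isopropoxy-12-methoxy-7-oxopodocarpa-8,11,13-trien-19,20-olide, via carboxylic acid 16 (not isolated), via mixed trifluoroacetic anhydride 17 (not isolated)
Conditions: CF3CO2H, CH2Cl2, rt; evaporate; then (CF3CO)2O, CH2Cl2, 0 °C to rt
Reagents that add atoms: none
Why: Acidolysis of the tert-butyl ester followed by intramolecular Friedel–Crafts acylation through the mixed anhydride closes ring B at C8, the only ortho position of the aryl group that carries hydrogen and one that is para to the 12-methoxy group; no stereocentre is formed and the trans A/B fusion follows from C5 and C10.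

Step 12
Reactants: 18 (4S,5R,10R)-11-isopropoxy-12-methoxy-7-oxopodocarpa-8,11,13-trien-19,20-olide
Product: 20 (4S,5R,10R)-11-hydroxy-12-methoxy-7-oxopodocarpa-8,11,13-trien-19,20-olide, via aryl dichloroborinate 19 (not isolated)
Conditions: BCl3, CH2Cl2, −78 to 0 °C; then H2O
Reagents that add atoms: none
Why: Lewis-acid cleavage of an aryl isopropyl ether by BCl3, which removes the secondary alkyl group as 2-chloropropane much faster than it demethylates an aryl methyl ether that is not next to a carbonyl group.

Step 13
Reactants: 20 (4S,5R,10R)-11-hydroxy-12-methoxy-7-oxopodocarpa-8,11,13-trien-19,20-olide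
Product: 21 (4S,5R,10R)-12-methoxy-7,11,14-trioxopodocarpa-8,12-dien-19,20-olide
Conditions: (KSO3)2NO (Fremy's salt, 2.5 equiv), KH2PO4, acetone/H2O, rt
Reagents that add atoms: Fremy's salt (dipotassium nitrosodisulfonate), [K+].[K+].[O]N(S(=O)(=O)[O-])S(=O)(=O)[O-]
Why: Teuber oxidation, in which the first equivalent of the nitroxide forms the phenoxyl radical and the second delivers oxygen to the free para position C14 to give the para-quinone.

Step 14
Reactants: 21 (4S,5R,10R)-12-methoxy-7,11,14-trioxopodocarpa-8,12-dien-19,20-olide; 22 isobutyric acid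
Product: 23 (4S,5R,10R)-12-methoxy-7,11,14-trioxoabieta-8,12-dien-19,20-olide
Conditions: 22 (5 equiv), AgNO3 (0.3 equiv), (NH4)2S2O8 (2 equiv), MeCN/H2O, 65 °C
Reagents that add atoms: none
Why: Silver-catalysed decarboxylative radical alkylation of a quinone (Minisci-type, persulfate as oxidant), in which the isopropyl radical adds to C13, the only quinone carbon that carries hydrogen, and re-oxidation restores the quinone.

Step 15
Reactants: 23 (4S,5R,10R)-12-methoxy-7,11,14-trioxoabieta-8,12-dien-19,20-olide
Product: 24 (4S,5R,10R)-11,14-dihydroxy-12-methoxy-7-oxoabieta-8,11,13-trien-19,20-olide (CNP0159814.2)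
Conditions: Na2S2O4, EtOAc/H2O, rt
Reagents that add atoms: none
Why: Dithionite reduction of the para-quinone to the hydroquinone, which is stabilised by the hydrogen bond between the 14-hydroxyl group and the C7 ketone; ketone, lactone and methyl ether are inert.

**Compound list**

1 | 2-bromo-6-methoxyphenol | COc1cccc(Br)c1O | starting material
2 | 1-bromo-2-isopropoxy-3-methoxybenzene | COc1cccc(Br)c1OC(C)C | intermediate
3 | diethyl malonate | CCOC(=O)CC(=O)OCC | starting material
4 | diethyl 2-(2-isopropoxy-3-methoxyphenyl)malonate | CCOC(=O)C(C(=O)OCC)c1cccc(OC)c1OC(C)C | intermediate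
5 | (2-bromoethoxy)(tert-butyl)dimethylsilane | BrCCO[Si](C)(C)C(C)(C)C | starting material
6 | diethyl 2-[2-(tert-butyldimethylsilyloxy)ethyl]-2-(2-isopropoxy-3-methoxyphenyl)malonate | CCOC(=O)C(CCO[Si](C)(C)C(C)(C)C)(C(=O)OCC)c1cccc(OC)c1OC(C)C | intermediate
7 | 2-[2-(tert-butyldimethylsilyloxy)ethyl]-2-(2-isopropoxy-3-methoxyphenyl)propane-1,3-diol | OCC(CO)(CCO[Si](C)(C)C(C)(C)C)c1cccc(OC)c1OC(C)C | intermediate
8 | vinyl methacrylate | C=COC(=O)C(C)=C | starting material
9 | (S)-2-[2-(tert-butyldimethylsilyloxy)ethyl]-3-hydroxy-2-(2-isopropoxy-3-methoxyphenyl)propyl methacrylate | OC[C@](c1cccc(OC)c1OC(C)C)(COC(=O)C(C)=C)CCO[Si](C)(C)C(C)(C)C | intermediate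
10 | (R)-4-(tert-butyldimethylsilyloxy)-2-formyl-2-(2-isopropoxy-3-methoxyphenyl)butyl methacrylate | O=C[C@](c1cccc(OC)c1OC(C)C)(COC(=O)C(C)=C)CCO[Si](C)(C)C(C)(C)C | intermediate
11 | tert-butyl (triphenylphosphoranylidene)acetate | CC(C)(C)OC(=O)C=P(c1ccccc1)(c1ccccc1)c1ccccc1 | starting material
12 | tert-butyl (R,E)-6-(tert-butyldimethylsilyloxy)-4-(2-isopropoxy-3-methoxyphenyl)-4-[(methacryloyloxy)methyl]hex-2-enoate | CC(C)(C)OC(=O)/C=C/[C@](c1cccc(OC)c1OC(C)C)(COC(=O)C(C)=C)CCO[Si](C)(C)C(C)(C)C | intermediate
13 | tert-butyl (R,E)-6-hydroxy-4-(2-isopropoxy-3-methoxyphenyl)-4-[(methacryloyloxy)methyl]hex-2-enoate | CC(C)(C)OC(=O)/C=C/[C@](c1cccc(OC)c1OC(C)C)(COC(=O)C(C)=C)CCO | intermediate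
14 | tert-butyl (R,E)-6-iodo-4-(2-isopropoxy-3-methoxyphenyl)-4-[(methacryloyloxy)methyl]hex-2-enoate | CC(C)(C)OC(=O)/C=C/[C@](c1cccc(OC)c1OC(C)C)(COC(=O)C(C)=C)CCI | intermediate
15 | tert-butyl 2-[(1S,5R,9R)-5-(2-isopropoxy-3-methoxyphenyl)-1-methyl-2-oxo-3-oxabicyclo[3.3.1]nonan-9-yl]acetate | CC(C)(C)OC(=O)C[C@@H]1[C@@]2(c3cccc(OC)c3OC(C)C)CCC[C@]1(C)C(=O)OC2 | intermediate
16 | 2-[(1S,5R,9R)-5-(2-isopropoxy-3-methoxyphenyl)-1-methyl-2-oxo-3-oxabicyclo[3.3.1]nonan-9-yl]acetic acid | OC(=O)C[C@@H]1[C@@]2(c3cccc(OC)c3OC(C)C)CCC[C@]1(C)C(=O)OC2 | intermediate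
17 | mixed anhydride of 16 with trifluoroacetic acid | O=C(OC(=O)C(F)(F)F)C[C@@H]1[C@@]2(c3cccc(OC)c3OC(C)C)CCC[C@]1(C)C(=O)OC2 | intermediate
18 | (4S,5R,10R)-11-isopropoxy-12-methoxy-7-oxopodocarpa-8,11,13-trien-19,20-olide | COc1c(OC(C)C)c2c(cc1)C(=O)C[C@@H]1[C@]23CCC[C@]1(C)C(=O)OC3 | intermediate
19 | 11-O-dichloroboryl derivative of 20 (aryl dichloroborinate) | COc1c(OB(Cl)Cl)c2c(cc1)C(=O)C[C@@H]1[C@]23CCC[C@]1(C)C(=O)OC3 | intermediate
20 | (4S,5R,10R)-11-hydroxy-12-methoxy-7-oxopodocarpa-8,11,13-trien-19,20-olide | COc1c(O)c2c(cc1)C(=O)C[C@@H]1[C@]23CCC[C@]1(C)C(=O)OC3 | intermediate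
21 | (4S,5R,10R)-12-methoxy-7,11,14-trioxopodocarpa-8,12-dien-19,20-olide | COC1C(=O)C2=C(C(=O)C=1)C(=O)C[C@@H]1[C@]23CCC[C@]1(C)C(=O)OC3 | intermediate
22 | isobutyric acid | CC(C)C(=O)O | starting material
23 | (4S,5R,10R)-12-methoxy-7,11,14-trioxoabieta-8,12-dien-19,20-olide | COC1C(=O)C2=C(C(=O)C=1C(C)C)C(=O)C[C@@H]1[C@]23CCC[C@]1(C)C(=O)OC3 | intermediate
24 | (4S,5R,10R)-11,14-dihydroxy-12-methoxy-7-oxoabieta-8,11,13-trien-19,20-olide (CNP0159814.2) | COc1c(O)c2c(c(O)c1C(C)C)C(=O)C[C@@H]1[C@]23CCC[C@]1(C)C(=O)OC3 | target

**Step count and risks**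

Total step count: 15. Longest linear sequence: 15 steps (from 1 to 24).

Steps most likely to fail:

1. Step 10 (key cascade). What may go wrong: hydrogen transfer to the primary C2 radical, or hydrosilylation of an acrylate, outruns the slow 8-endo ring closure; less likely, the C4 radical attacks the other face of C5. The fallback sets out from 14 and returns at 15. It makes the first bond intermolecularly and closes the lactone afterwards. Iodide 14 is treated with (Me3Si)3SiH/AIBN and an excess of methyl methacrylate in PhH at 80 °C. Giese addition of the C2 radical to the external acceptor and 6-exo cyclisation of the adduct radical onto the enoate should give the cyclohexane triester F1, of which the C4 epimer with the methyl ester cis to the C20 arm is the useful one. K2CO3 in MeOH then exchanges the pendant methacrylate for the neighbouring C19 methyl ester, which lactonises F1 to 15; the other C4 epimer cannot lactonise and is separated.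

2. Step 5 (desymmetrisation). What may go wrong: poor discrimination of the enantiotopic hydroxymethyl groups with the methacrylate donor, or loss of enantiopurity by 1,3-acyl migration before step 6. The fallback sets out from 7 and returns at 12. It uses the established benzoate donor as a temporary group. Diol 7, vinyl benzoate and the same dinuclear zinc catalyst give the monobenzoate F2. Dess–Martin oxidation gives the aldehyde F3, and Wittig reaction with 11 gives the enoate F4. K2CO3 in MeOH removes the benzoate to give the hydroxymethyl enoate F5, which methacryloyl chloride, Et3N and DMAP convert into 12.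

3. Step 14 (late isopropylation). What may go wrong: low conversion, or unselective attack of sulfate and alkyl radicals on the functionalised quinone. The fallback sets out from 21 and returns at 24. It replaces the radical alkylation by halogenation and cross-coupling. Br2 followed by Et3N gives the bromoquinone F6. Suzuki–Miyaura coupling with isopropenylboronic acid pinacol ester (Pd(PPh3)4, K2CO3, dioxane/H2O) gives the isopropenylquinone F7. Hydrogenation (H2, palladium on carbon, EtOAc) reduces the alkene and the quinone and should give 24 directly.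

**Further compounds**

F1 | step 10 | methyl (1S,2R,3R)-2-(2-tert-butoxy-2-oxoethyl)-3-(2-isopropoxy-3-methoxyphenyl)-3-[(methacryloyloxy)methyl]-1-methylcyclohexane-1-carboxylate | CC(C)(C)OC(=O)C[C@@H]1[C@@](COC(=O)C(C)=C)(c2cccc(OC)c2OC(C)C)CCC[C@]1(C)C(=O)OC
F2 | step 5 | (S)-2-[2-(tert-butyldimethylsilyloxy)ethyl]-3-hydroxy-2-(2-isopropoxy-3-methoxyphenyl)propyl benzoate | OC[C@](c1cccc(OC)c1OC(C)C)(COC(=O)c1ccccc1)CCO[Si](C)(C)C(C)(C)C
F3 | step 5 | (R)-4-(tert-butyldimethylsilyloxy)-2-formyl-2-(2-isopropoxy-3-methoxyphenyl)butyl benzoate | O=C[C@](c1cccc(OC)c1OC(C)C)(COC(=O)c1ccccc1)CCO[Si](C)(C)C(C)(C)C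
F4 | step 5 | tert-butyl (R,E)-4-[(benzoyloxy)methyl]-6-(tert-butyldimethylsilyloxy)-4-(2-isopropoxy-3-methoxyphenyl)hex-2-enoate | CC(C)(C)OC(=O)/C=C/[C@](c1cccc(OC)c1OC(C)C)(COC(=O)c1ccccc1)CCO[Si](C)(C)C(C)(C)C
F5 | step 5 | tert-butyl (R,E)-6-(tert-butyldimethylsilyloxy)-4-(hydroxymethyl)-4-(2-isopropoxy-3-methoxyphenyl)hex-2-enoate | CC(C)(C)OC(=O)/C=C/[C@](c1cccc(OC)c1OC(C)C)(CO)CCO[Si](C)(C)C(C)(C)C
F6 | step 14 | (4S,5R,10R)-13-bromo-12-methoxy-7,11,14-trioxopodocarpa-8,12-dien-19,20-olide | COC1C(=O)C2=C(C(=O)C=1Br)C(=O)C[C@@H]1[C@]23CCC[C@]1(C)C(=O)OC3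
F7 | step 14 | (4S,5R,10R)-13-isopropenyl-12-methoxy-7,11,14-trioxopodocarpa-8,12-dien-19,20-olide | COC1C(=O)C2=C(C(=O)C=1C(C)=C)C(=O)C[C@@H]1[C@]23CCC[C@]1(C)C(=O)OC3
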